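The numbers in the tables were computed for an exercise.

Cedar still reads 44% of its E at 120 min, while maple, with more Z for each E, reads 1%, so the examiner's first question is what the end of such a flask can be read from.

| flask | E | Z | remark | time |
|---|---|---|---|---|
| cedar | 0.020 M (fed, over 4.0 min) | 0.0066 M | run made earlier; the fed solution adds 0.25 times the starting volume |  |
| alder | 0.020 M (fed, over 4.0 min) | 0.042 M | run made earlier; the fed solution adds 0.25 times the starting volume |  |
| maple | 0.026 M (fed, over 4.0 min) | 0.022 M | run made earlier; the fed solution adds 0.25 times the starting volume |  |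
| grey | 0.030 M (fed, over 4.0 min) | 0.0600 M | the fed solution adds 0.25 times the starting volume | 2.0 h |
| green | 0.020 M (fed, over 2.0 min) | 0.00800 M | the fed solution adds 0.25 times the starting volume | 2.0 h |
| blue | 0.020 M (fed, over 15 min) | 0.0220 M | the fed solution adds 0.25 times the starting volume | 2.0 h |
| teal | 0.020 M (fed, over 4.0 min) | 0.0220 M | the fed solution adds 0.25 times the starting volume | 2.0 h |
| amber | 0.030 M (fed, over 6.0 min) | 0.0220 M | the fed solution adds 0.25 times the starting volume | 2.0 h |

| run | time / min | Q / % | E / % |
|---|---|---|---|
| cedar | 15.0 | 8 | 62 |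
| cedar | 30.0 | 6 | 46 |
| cedar | 50.0 | 8 | 41 |
| cedar | 60.0 | 7 | 42 |
| cedar | 80.0 | 7 | 42 |
| cedar | 90.0 | 8 | 43 |
| cedar | 120 | 4 | 44 |
| alder | 6.00 | 28 | 27 |
| alder | 20.0 | 53 | 0 |
| alder | 30.0 | 48 | 1 |
| alder | 50.0 | 52 | 0 |
| alder | 80.0 | 42 | 1 |
| alder | 90.0 | 41 | 0 |
| alder | 120 | 34 | 0 |
| maple | 10.0 | 21 | 23 |
| maple | 20.0 | 26 | 6 |
| maple | 30.0 | 33 | 0 |
| maple | 60.0 | 30 | 0 |
| maple | 120 | 33 | 1 |

(scatter of a reading: 2 percentage points)

- every charge counts on the volume at the start, and the solution that is fed holds the whole dose

- the flasks by amount of Q, in percent of the E charged, highest first, at 2.0 h (grey / green / blue / teal / amber)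
- the same order at 25 min (grey / green / blue / teal / amber)
- the amount of Q, in percent of the E charged of the flask you put first, at 2.0 h
- the amount of Q, in percent of the E charged of the flask you put last, at 2.0 h

*What do you read the end of a lean flask from?* From r, the charge cZ over the charge cE, which is 0.330 in cedar and 0.846 in maple, and I take as their ends the Q readings from 30.0 min on, which stay level within the scatter of 2 percentage points and average 6.67% and 32.0%.

*And what do you carry from two flasks?* The yield slope, the fraction of the E charged that ends as Q for each further equivalent of Z, 0.491 as read from these readings, so that at the margin each Q costs 2.04 equivalents of Z.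

*Then reckon.* Drawing the line from cedar through maple, I get green at r = 0.400 ending near 10.1%, amber at 0.733 near 26.5%, and teal at 1.10 near 44.5%, which is still below alder's reading of 53%.

*Your weak spot is grey, surely?* It is, because at r = 2.00 the line gives 88.7%, more than alder's reading of 53% at 20.0 min, so I drop the line there and take alder's own fall to 34% at 120 min as my figure for grey's end.

*And blue, and the earlier time?* The line has no term for feed time, so blue stays level with teal at 2.0 h, and I place it second. At 25 min I put grey first, since alder reads 48% at 30.0 min, above the 44.5% my line gives teal, and I place blue behind teal, its feed lasting 15 min against 4.0 min.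

The forecast orders the flasks teal > blue > grey > amber > green at 2.0 h and grey > teal > blue > amber > green at 25 min, with teal at 46% (40% to 52%), reasoned as “Z just sufficient, little left to erode Q”, and green at 10% (7% to 14%). It parts from my reckoning on blue, which it sets at about 35 percent, on grey at about 29 and on amber at about 23.

The flasks give teal > blue > grey > amber > green at 2.0 h and grey > teal > blue > amber > green at 25 min.

    E + Z → D + X (k = 0.140 L mol⁻¹ s⁻¹)
    Z + D → Q + X (k = 0.240 L mol⁻¹ s⁻¹)
    Z + Q → G + X (k = 0.0120 L mol⁻¹ s⁻¹)
    Z + G → L + X (k = 0.220 L mol⁻¹ s⁻¹)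
    E + X → J (k = 0.240 L mol⁻¹ s⁻¹)

Teal ends at 43.9% against the line's 44.5%, green at 9.80% against 10.1%, and blue at 41.9%. In teal at 0.0754 h, E has a half-life of 0.11 h by the step with Z and 0.19 h by the step with X, a ratio of 1.65. Of teal's E, 47.7% stands as J at 2.00 h. The neighbour of teal with 0.013 M of Z has r = 0.650, where the slope gives 22.4%, and at 2.00 h that flask holds 22.5% Q.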